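**Assumption:** locants C1–C20 follow labdane numbering (C1–C2 is the CH2CO2H arm on C10; C4 with C18/C19 and C3 is the C(CH3)2CO2H arm on C5; primed locants belong to the diol half); TMSE = 2-(trimethylsilyl)ethyl; all reagents named on the reagent lines are bought.

## Retrosynthetic overview

1. The C3–O–C15′ ester is cut to acid 19 (vinyl half) and diazoketone 27 (diol half), joined by carbenoid O–H insertion; the C14′ carbinol comes from substrate-controlled reduction of the resulting ketone.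
2. Ring C of each half is made by an oxa-Diels–Alder reaction of one common diene 14, with butane-2,3-dione (vinyl half) or benzyl glyoxylate (diol half, followed by equatorial C-methylation at C13); C9–H comes from hydrogenation.
3. Diene 14 comes from enone 11 by reductive enol triflation and Stille vinylation.
4. Ring B and both acid arms come from (S)-carvone: Michael addition of an isobutyrate enolate, trans alkylation with methyl bromoacetate, C8 methylation, then excision of the isopropenyl group.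
5. Ring order: B (bought as carvone) → C (cycloaddition, once per half) → union of the halves → deprotection.

## Route

**Step 1**
Reactants: 1 2-methylpropanoyl chloride; 2 2-(trimethylsilyl)ethanol
Product: 3 2-(trimethylsilyl)ethyl 2-methylpropanoate
Conditions: pyridine, DMAP (cat.), CH2Cl2, 0 °C → rt
Reagents that add atoms: none
Why: Nucleophilic acyl substitution gives the fluoride-cleavable TMSE ester that becomes the hindered C3 carboxyl.

**Step 2**
Reactants: 3 2-(trimethylsilyl)ethyl 2-methylpropanoate; 4 (S)-carvone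
Product: 7 keto diester, via lithium ester enolate 5 (not isolated), via lithium ketone enolate 6 (not isolated)
Conditions: 3, LiN(i-Pr)2, THF, −78 °C; 4, −78 → −20 °C; then BrCH2CO2Me, DMPU, −40 → 0 °C
Reagents that add atoms: methyl bromoacetate, COC(=O)CBr
Why: Tandem Michael addition–enolate alkylation: the enolate adds to C5 trans to the isopropenyl group (axial attack) and the new enolate is alkylated at C10 anti to the fresh C5 substituent, so the carvone stereocentre sets C5 and the C10 quaternary centre.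

**Step 3**
Reactants: 7 keto diester
Product: 9 C8-methyl keto diester, via lithium enolate 8 (not isolated)
Conditions: LiN(i-Pr)2, THF, −78 °C; MeI, −78 → −30 °C
Reagents that add atoms: iodomethane, CI
Why: Kinetic enolate alkylation at the only enolisable ketone α-carbon (C8) installs C17; the C8 configuration does not matter because C8 becomes sp2 in the next step.

**Step 4**
Reactants: 9 C8-methyl keto diester
Product: 11 enone, via methoxy hydroperoxide 10 (not isolated)
Conditions: O3, CH2Cl2/MeOH, −78 °C; then FeSO4·7H2O, Cu(OAc)2·H2O, −20 °C → rt; DBU (cat.) in the work-up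
Reagents that add atoms: none
Why: Ozonolysis of the isopropenyl group followed by Schreiber-type iron/copper fragmentation (alkoxyl-radical β-scission, then copper-mediated oxidative elimination) removes the three-carbon unit and leaves the conjugated C7=C8 bond.

**Step 5**
Reactants: 11 enone
Product: 13 enol triflate, via lithium enolate 12 (not isolated)
Conditions: LiBH(s-Bu)3, THF, −78 °C; then PhNTf2, −78 → 0 °C
Reagents that add atoms: N-phenylbis(trifluoromethanesulfonimide), O=S(=O)(N(c1ccccc1)S(=O)(=O)C(F)(F)F)C(F)(F)F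
Why: Conjugate hydride reduction of the β-unsubstituted enone gives the regiodefined C8=C9 enolate, which is O-sulfonylated (reductive enol triflation); no stereocentre is formed.

**Step 6**
Reactants: 13 enol triflate
Product: 14 diene
Conditions: CH2=CHSnBu3, Pd(PPh3)4 (5 mol %), LiCl, THF, 65 °C
Reagents that add atoms: tributyl(vinyl)stannane, C=C[Sn](CCCC)(CCCC)CCCC
Why: Stille cross-coupling of the hindered cyclohexenyl triflate gives the 1-vinylcyclohexene diene C8=C9–C11=C12.

**Step 7**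
Reactants: 14 diene
Product: 15 acetyl dihydropyran
Conditions: butane-2,3-dione (3 equiv), Cu(OTf)2 (10 mol %), 2,2′-bipyridine (10 mol %), CH2Cl2, 0 °C → rt
Reagents that add atoms: butane-2,3-dione, CC(=O)C(C)=O
Why: Lewis acid-catalysed hetero-Diels–Alder reaction forms ring C, with the carbonyl carbon bonding to the unsubstituted terminus C12 and oxygen to C8 on the diene face anti to the pseudo-axial C20 methyl (sets C8), and with acetyl endo so that C13 carries an equatorial acetyl and an axial methyl.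

**Step 8**
Reactants: 15 acetyl dihydropyran
Product: 16 tetrahydropyran ketone
Conditions: H2 (4 atm), 10% Pd/C, EtOAc, rt
Reagents that add atoms: none
Why: Catalytic hydrogenation of C9=C11 from the face opposite the two axial methyls C17 and C20 puts 9-H anti to them, giving the trans B/C fusion.

**Step 9**
Reactants: 16 tetrahydropyran ketone
Product: 17 carbinol
Conditions: NaBH4, MeOH, 0 °C
Reagents that add atoms: none
Why: Chemoselective borohydride reduction of the methyl ketone beside the esters; the C14 configuration is lost in the next step.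

**Step 10**
Reactants: 17 carbinol
Product: 18 vinyl diester
Conditions: Ph2S[OC(CF3)2Ph]2 (Martin sulfurane), benzene, rt
Reagents that add atoms: none
Why: Martin sulfurane dehydration (E2 through the alkoxysulfonium ion) can only remove a hydrogen from the C15 methyl, giving the C14=C15 vinyl group without touching C13.

**Step 11**
Reactants: 18 vinyl diester
Product: 19 vinyl-half acid
Conditions: Bu4NF, THF, rt; dilute aq. HCl work-up
Reagents that add atoms: none
Why: Fluoride attack at silicon fragments the TMSE ester (loss of ethene) and frees the hindered C3 acid while the methyl ester stays.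

**Step 12**
Reactants: 20 dibenzyl fumarate
Product: 21 benzyl glyoxylate
Conditions: O3, CH2Cl2, −78 °C; Me2S, → rt
Reagents that add atoms: ozone, [O-][O+]=O
Why: Ozonolysis (1,3-dipolar cycloaddition and cycloreversion, reductive work-up) cleaves the fumarate into two molecules of the glyoxylate.

**Step 13**
Reactants: 14 diene; 21 benzyl glyoxylate
Product: 22 benzyl ester dihydropyran
Conditions: 21 (3 equiv), Cu(OTf)2 (10 mol %), 2,2′-bipyridine (10 mol %), CH2Cl2, 0 °C → rt
Reagents that add atoms: none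
Why: The same hetero-Diels–Alder reaction forms ring C of the second half with C8 set as in step 7; C13 is left open because it is enolised next.

**Step 14**
Reactants: 22 benzyl ester dihydropyran
Product: 24 C13-methyl benzyl ester, via lithium ester enolate 23 (not isolated)
Conditions: LiN(i-Pr)2, THF, −78 °C; MeI, −78 → −40 °C
Reagents that add atoms: iodomethane, CI
Why: Enolate alkylation: the α-alkoxy ester is deprotonated in preference to the neopentyl-type methyl ester, and iodomethane approaches the exocyclic enolate anti to the syn-axial C17 methyl, giving equatorial C16 and axial carboxyl (13R).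

**Step 15**
Reactants: 24 C13-methyl benzyl ester
Product: 25 C14 acid
Conditions: H2 (4 atm), 10% Pd/C, EtOAc, rt
Reagents that add atoms: none
Why: One hydrogenation saturates C9=C11 from the face anti to C17 and C20 (9-H as in step 8) and hydrogenolyses the benzyl ester.

**Step 16**
Reactants: 25 C14 acid
Product: 27 diazoketone, via acid chloride 26 (not isolated)
Conditions: (COCl)2, DMF (cat.), CH2Cl2, 0 °C; evaporate; CH2N2 (excess), Et2O, 0 °C
Reagents that add atoms: diazomethane, C=[N+]=[N-]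
Why: Acylation of diazomethane by the acid chloride (first stage of an Arndt–Eistert sequence) adds C15 and gives the α-diazoketone.

**Step 17**
Reactants: 19 vinyl-half acid; 27 diazoketone
Product: 28 keto ester dimer
Conditions: Rh2(OAc)4 (1 mol %), CH2Cl2, rt, slow addition of 27 to 19 (1.2 equiv)
Reagents that add atoms: none
Why: Rhodium-carbenoid O–H insertion into the carboxylic acid forms the C15′–O–C3 ester without having to activate the very hindered acid and leaves the C14′ ketone in place.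

**Step 18**
Reactants: 28 keto ester dimer
Product: 29 hydroxy ester dimer
Conditions: NaBH4, MeOH/CH2Cl2, −78 → −40 °C; AcOH quench
Reagents that add atoms: none
Why: Felkin–Anh reduction: hydride attacks the axial C14′ ketone anti to the ring C13′–O bond, which is also the face remote from the C17′ methyl, giving the 14′R carbinol.

**Step 19**
Reactants: 29 hydroxy ester dimer
Product: 31 target, via monoacid 30 (not isolated)
Conditions: Bu4NF, THF, rt; then LiOH·H2O, THF/MeOH/H2O, 0 °C → rt; dilute aq. HCl work-up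
Reagents that add atoms: lithium hydroxide, [Li+].[OH-]
Why: Fluoride fragmentation of the TMSE ester followed by saponification of the two unhindered methyl esters spares the neopentyl-type C3–O–C15′ ester and gives the tricarboxylic acid.

## Compound list

1 | 2-methylpropanoyl chloride | CC(C)C(=O)Cl | starting material
2 | 2-(trimethylsilyl)ethanol | C[Si](C)(C)CCO | starting material
3 | 2-(trimethylsilyl)ethyl 2-methylpropanoate | CC(C)C(=O)OCC[Si](C)(C)C | intermediate
4 | (S)-(+)-carvone, (5S)-2-methyl-5-(prop-1-en-2-yl)cyclohex-2-en-1-one | O=C1C(C)=CC[C@H](C(C)=C)C1 | starting material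
5 | lithium 2-methyl-1-[2-(trimethylsilyl)ethoxy]prop-1-en-1-olate (lithium enolate of 3) | [Li+].[O-]C(OCC[Si](C)(C)C)=C(C)C | intermediate
6 | lithium (3S,5S)-2-methyl-3-{2-methyl-1-oxo-1-[2-(trimethylsilyl)ethoxy]propan-2-yl}-5-(prop-1-en-2-yl)cyclohex-1-en-1-olate (Michael adduct enolate) | [Li+].[O-]C1=C(C)[C@@H](C(C)(C)C(=O)OCC[Si](C)(C)C)C[C@H](C(C)=C)C1 | intermediate
7 | methyl 2-[(1R,2S,4S)-1-methyl-6-oxo-4-(prop-1-en-2-yl)-2-{2-methyl-1-oxo-1-[2-(trimethylsilyl)ethoxy]propan-2-yl}cyclohexyl]acetate (CH2CO2Me trans to the C(CH3)2CO2TMSE group, which is trans to isopropenyl) | O=C1[C@](C)(CC(=O)OC)[C@@H](C(C)(C)C(=O)OCC[Si](C)(C)C)C[C@H](C(C)=C)C1 | intermediate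
8 | lithium enolate of 7 towards C8 (labdane C8=C9) | [Li+].[O-]C1=C[C@@H](C(C)=C)C[C@H](C(C)(C)C(=O)OCC[Si](C)(C)C)[C@@]1(C)CC(=O)OC | intermediate
9 | methyl 2-[(1R,2S,4S)-1,5-dimethyl-6-oxo-4-(prop-1-en-2-yl)-2-{2-methyl-1-oxo-1-[2-(trimethylsilyl)ethoxy]propan-2-yl}cyclohexyl]acetate (mixture of epimers at the new methyl-bearing carbon, labdane C8) | O=C1[C@](C)(CC(=O)OC)[C@@H](C(C)(C)C(=O)OCC[Si](C)(C)C)C[C@H](C(C)=C)C1C | intermediate
10 | 9 with the isopropenyl group replaced by 1-hydroperoxy-1-methoxyethyl (ring stereocentres as in 9) | O=C1[C@](C)(CC(=O)OC)[C@@H](C(C)(C)C(=O)OCC[Si](C)(C)C)C[C@H](C(C)(OC)OO)C1C | intermediate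
11 | methyl 2-[(1R,6S)-1,3-dimethyl-2-oxo-6-{2-methyl-1-oxo-1-[2-(trimethylsilyl)ethoxy]propan-2-yl}cyclohex-3-en-1-yl]acetate | O=C1[C@](C)(CC(=O)OC)[C@@H](C(C)(C)C(=O)OCC[Si](C)(C)C)CC=C1C | intermediate
12 | lithium (5S,6R)-6-(2-methoxy-2-oxoethyl)-2,6-dimethyl-5-{2-methyl-1-oxo-1-[2-(trimethylsilyl)ethoxy]propan-2-yl}cyclohex-1-en-1-olate | [Li+].[O-]C1=C(C)CC[C@H](C(C)(C)C(=O)OCC[Si](C)(C)C)[C@@]1(C)CC(=O)OC | intermediate
13 | methyl 2-[(1R,6S)-1,3-dimethyl-6-{2-methyl-1-oxo-1-[2-(trimethylsilyl)ethoxy]propan-2-yl}-2-[(trifluoromethylsulfonyl)oxy]cyclohex-2-en-1-yl]acetate | FC(F)(F)S(=O)(=O)OC1=C(C)CC[C@H](C(C)(C)C(=O)OCC[Si](C)(C)C)[C@@]1(C)CC(=O)OC | intermediate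
14 | methyl 2-[(1R,6S)-2-ethenyl-1,3-dimethyl-6-{2-methyl-1-oxo-1-[2-(trimethylsilyl)ethoxy]propan-2-yl}cyclohex-2-en-1-yl]acetate | C=CC1=C(C)CC[C@H](C(C)(C)C(=O)OCC[Si](C)(C)C)[C@@]1(C)CC(=O)OC | intermediate
15 | 2-methyl 3-TMSE (5S,8S,10R,13S)-8,13-epoxy-14-oxo-2,3-secolabd-9(11)-ene-2,3-dioate (acetyl equatorial, C16 axial on C13) | CC(=O)[C@]1(C)CC=C2[C@](C)(CC(=O)OC)[C@@H](C(C)(C)C(=O)OCC[Si](C)(C)C)CC[C@]2(C)O1 | intermediate
16 | 2-methyl 3-TMSE (5S,8S,9S,10R,13S)-8,13-epoxy-14-oxo-2,3-secolabdane-2,3-dioate | CC(=O)[C@]1(C)CC[C@H]2[C@](C)(CC(=O)OC)[C@@H](C(C)(C)C(=O)OCC[Si](C)(C)C)CC[C@]2(C)O1 | intermediate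
17 | 2-methyl 3-TMSE (5S,8S,9S,10R,13S)-8,13-epoxy-14-hydroxy-2,3-secolabdane-2,3-dioate (C14 epimers) | CC(O)[C@]1(C)CC[C@H]2[C@](C)(CC(=O)OC)[C@@H](C(C)(C)C(=O)OCC[Si](C)(C)C)CC[C@]2(C)O1 | intermediate
18 | 2-methyl 3-TMSE (5S,8S,9S,10R,13S)-8,13-epoxy-2,3-secolabd-14-ene-2,3-dioate | C=C[C@]1(C)CC[C@H]2[C@](C)(CC(=O)OC)[C@@H](C(C)(C)C(=O)OCC[Si](C)(C)C)CC[C@]2(C)O1 | intermediate
19 | (5S,8S,9S,10R,13S)-8,13-epoxy-2-methoxy-2-oxo-2,3-secolabd-14-en-3-oic acid (vinyl-half acid) | C=C[C@]1(C)CC[C@H]2[C@](C)(CC(=O)OC)[C@@H](C(C)(C)C(=O)O)CC[C@]2(C)O1 | intermediate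
20 | dibenzyl (E)-but-2-enedioate (dibenzyl fumarate) | O=C(OCc1ccccc1)/C=C/C(=O)OCc1ccccc1 | starting material
21 | benzyl 2-oxoacetate (benzyl glyoxylate) | O=CC(=O)OCc1ccccc1 | intermediate
22 | 14-benzyl 2-methyl 3-TMSE (5S,8S,10R)-8,13-epoxy-15,16-dinor-2,3-secolabd-9(11)-ene-2,3,14-trioate (C13 epimers) | O=C(OCc1ccccc1)C1CC=C2[C@](C)(CC(=O)OC)[C@@H](C(C)(C)C(=O)OCC[Si](C)(C)C)CC[C@]2(C)O1 | intermediate
23 | lithium enolate of 22 at C13 (exocyclic C13=C14) | [Li+].[O-]C(OCc1ccccc1)=C1CC=C2[C@](C)(CC(=O)OC)[C@@H](C(C)(C)C(=O)OCC[Si](C)(C)C)CC[C@]2(C)O1 | intermediate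
24 | 14-benzyl 2-methyl 3-TMSE (5S,8S,10R,13R)-8,13-epoxy-15-nor-2,3-secolabd-9(11)-ene-2,3,14-trioate (C16 equatorial, carboxyl axial) | O=C(OCc1ccccc1)[C@@]1(C)CC=C2[C@](C)(CC(=O)OC)[C@@H](C(C)(C)C(=O)OCC[Si](C)(C)C)CC[C@]2(C)O1 | intermediate
25 | (5S,8S,9S,10R,13R)-8,13-epoxy-2-methoxy-2-oxo-3-oxo-3-[2-(trimethylsilyl)ethoxy]-15-nor-2,3-secolabdan-14-oic acid | OC(=O)[C@@]1(C)CC[C@H]2[C@](C)(CC(=O)OC)[C@@H](C(C)(C)C(=O)OCC[Si](C)(C)C)CC[C@]2(C)O1 | intermediate
26 | acid chloride of 25 (C14 carbonyl chloride) | ClC(=O)[C@@]1(C)CC[C@H]2[C@](C)(CC(=O)OC)[C@@H](C(C)(C)C(=O)OCC[Si](C)(C)C)CC[C@]2(C)O1 | intermediate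
27 | 2-methyl 3-TMSE (5S,8S,9S,10R,13R)-15-diazo-8,13-epoxy-14-oxo-2,3-secolabdane-2,3-dioate | [N-]=[N+]=CC(=O)[C@@]1(C)CC[C@H]2[C@](C)(CC(=O)OC)[C@@H](C(C)(C)C(=O)OCC[Si](C)(C)C)CC[C@]2(C)O1 | intermediate
28 | keto ester dimer: C3 carboxyl of 19 esterified with the C15′ oxygen of the (5′S,8′S,9′S,10′R,13′R)-14′-oxo unit (2-Me, 2′-Me, 3′-TMSE esters) | C=C[C@]1(C)CC[C@H]2[C@](C)(CC(=O)OC)[C@@H](C(C)(C)C(=O)OCC(=O)[C@@]3(C)CC[C@H]4[C@](C)(CC(=O)OC)[C@@H](C(C)(C)C(=O)OCC[Si](C)(C)C)CC[C@]4(C)O3)CC[C@]2(C)O1 | intermediate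
29 | hydroxy ester dimer: as 28 with (14′R)-hydroxyl | C=C[C@]1(C)CC[C@H]2[C@](C)(CC(=O)OC)[C@@H](C(C)(C)C(=O)OC[C@@H](O)[C@@]3(C)CC[C@H]4[C@](C)(CC(=O)OC)[C@@H](C(C)(C)C(=O)OCC[Si](C)(C)C)CC[C@]4(C)O3)CC[C@]2(C)O1 | intermediate
30 | monoacid: as 29 with free C3′ acid, both C2 methyl esters intact | C=C[C@]1(C)CC[C@H]2[C@](C)(CC(=O)OC)[C@@H](C(C)(C)C(=O)OC[C@@H](O)[C@@]3(C)CC[C@H]4[C@](C)(CC(=O)OC)[C@@H](C(C)(C)C(=O)O)CC[C@]4(C)O3)CC[C@]2(C)O1 | intermediate
31 | CNP0107285.2 (5S,8S,9S,10R,13S / 5′S,8′S,9′S,10′R,13′R,14′R) | C=C[C@]1(C)CC[C@H]2[C@](C)(CC(=O)O)[C@@H](C(C)(C)C(=O)OC[C@@H](O)[C@@]3(C)CC[C@H]4[C@](C)(CC(=O)O)[C@@H](C(C)(C)C(=O)O)CC[C@]4(C)O3)CC[C@]2(C)O1 | target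

## Step count and risks

Total: 19 steps. Longest linear sequence: 14 steps (1–11, then 17–19).

**Step 2 (one-pot Michael addition/alkylation).** The ester enolate may add 1,2 or the ketone enolate may scramble before it is alkylated at the hindered C10. The fallback sets out from 3 and 4 and makes the same bonds stepwise through silicon. Ester 3 is converted (LiN(i-Pr)2, Me3SiCl) into its ketene silyl acetal F1. F1 adds to 4 in a Mukaiyama–Michael reaction (cat. Me3SiOTf, CH2Cl2, −78 °C) to give the isolable trimethylsilyl enol ether F2. MeLi then releases the regiodefined lithium enolate 6, which is alkylated with methyl bromoacetate, and the route is rejoined at 7.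

**Step 7 (hetero-Diels–Alder with butane-2,3-dione).** The twisted, hindered diene may react sluggishly, and the endo preference that fixes C13 may be low. The fallback sets out from 14 and no longer relies on the cycloaddition for C13. Diene 14 is combined with benzyl 2-oxopropanoate under the same catalyst to give the benzyl ester cycloadduct F3 (either C13 epimer is usable). Hydrogenation over Pd/C gives the C14 acid F4. Oxidative decarboxylation with Pb(OAc)4 gives the C13 acetoxy ketal F5. Ionisation with BF3·OEt2 in the presence of potassium vinyltrifluoroborate then delivers the vinyl group to the oxocarbenium ion from the equatorial direction, anti to the syn-axial C17 methyl, and the route is rejoined at 18.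

**Step 18 (C14′ configuration from ketone reduction).** The facial preference may turn out opposite to the Felkin–Anh prediction. The fallback sets out from 25 and exchanges the roles of hydrogen and carbon nucleophile at C14′, so that the same facial bias gives the other carbinol configuration. Acid 25 is reduced with BH3·SMe2 to the primary alcohol F6 and oxidised with Dess–Martin periodinane to the aldehyde F7. (i-PrO)Me2SiCH2MgCl is added to give the β-hydroxysilane F8, and Tamao oxidation (H2O2, KF, KHCO3) gives the 14′,15′-diol F9. Acid 19 is converted with 1-chloro-N,N,2-trimethylprop-1-en-1-amine into the acid chloride F10, which acylates only the primary hydroxyl of F9 (pyridine, DMAP), and the route is rejoined at 29.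

## Further compounds

F1 | step 2 | 2-methyl-1-[2-(trimethylsilyl)ethoxy]-1-(trimethylsilyloxy)prop-1-ene (ketene silyl acetal of 3) | CC(C)=C(OCC[Si](C)(C)C)O[Si](C)(C)C
F2 | step 2 | trimethylsilyl enol ether of the Michael adduct (silyl analogue of 6) | C[Si](C)(C)OC1=C(C)[C@@H](C(C)(C)C(=O)OCC[Si](C)(C)C)C[C@H](C(C)=C)C1
F3 | step 7 | 14-benzyl 2-methyl 3-TMSE (5S,8S,10R)-8,13-epoxy-15-nor-2,3-secolabd-9(11)-ene-2,3,14-trioate (C13 epimers) | O=C(OCc1ccccc1)C1(C)CC=C2[C@](C)(CC(=O)OC)[C@@H](C(C)(C)C(=O)OCC[Si](C)(C)C)CC[C@]2(C)O1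
F4 | step 7 | corresponding saturated (9S) C14 acid (C13 epimers) | OC(=O)C1(C)CC[C@H]2[C@](C)(CC(=O)OC)[C@@H](C(C)(C)C(=O)OCC[Si](C)(C)C)CC[C@]2(C)O1
F5 | step 7 | 13-acetoxy-8,13-epoxy-14,15-dinor ketal (C13 epimers) | CC(=O)OC1(C)CC[C@H]2[C@](C)(CC(=O)OC)[C@@H](C(C)(C)C(=O)OCC[Si](C)(C)C)CC[C@]2(C)O1
F6 | step 18 | (13R)-14-hydroxy-15-nor alcohol from 25 | OC[C@@]1(C)CC[C@H]2[C@](C)(CC(=O)OC)[C@@H](C(C)(C)C(=O)OCC[Si](C)(C)C)CC[C@]2(C)O1
F7 | step 18 | (13R)-15-nor-14-al | O=C[C@@]1(C)CC[C@H]2[C@](C)(CC(=O)OC)[C@@H](C(C)(C)C(=O)OCC[Si](C)(C)C)CC[C@]2(C)O1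
F8 | step 18 | (13R,14S)-14-hydroxy-15-[isopropoxy(dimethyl)silyl] adduct | CC(C)O[Si](C)(C)C[C@@H](O)[C@@]1(C)CC[C@H]2[C@](C)(CC(=O)OC)[C@@H](C(C)(C)C(=O)OCC[Si](C)(C)C)CC[C@]2(C)O1
F9 | step 18 | (13R,14R)-14,15-diol (2-methyl, 3-TMSE diester) | OC[C@@H](O)[C@@]1(C)CC[C@H]2[C@](C)(CC(=O)OC)[C@@H](C(C)(C)C(=O)OCC[Si](C)(C)C)CC[C@]2(C)O1
F10 | step 18 | acid chloride of 19 | C=C[C@]1(C)CC[C@H]2[C@](C)(CC(=O)OC)[C@@H](C(C)(C)C(=O)Cl)CC[C@]2(C)O1
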